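**Retrosynthetic overview**
- Final operations: global desilylation; the (Z)-enal comes from Babler–Dauben oxidative transposition of an isopropenyl carbinol made from the ring ketone.
- The trisubstituted (E)-alkene is formed by a B-alkyl Suzuki coupling of a cyclohexyl-ethyl borane (fragment A) with an oxolanyl (E)-vinyl iodide (fragment B).
- Fragment A: the cyclohexane is bought as benzoquinone monoketal; asymmetric Rh alkenyl 1,4-addition, two α′-alkylations (quaternary carbon), hydrogenation, organocerium methyl addition (tertiary alcohol).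
- Fragment B: Negishi carboalumination/glycidyl ether opening, hydroxyl-directed epoxidation, Mitsunobu inversion, acid 5-endo epoxide opening (oxolane ring), then CH2OBn → alkyne → vinyl iodide.
- Ring order: cyclohexane present from the start; oxolane closed in fragment B (step 13); no ring is formed after the coupling.

Assumption: the target is taken exactly as drawn (enal 2Z, side-chain alkene E, six stereocentres) and compounds 1, 2, 13, 14 and 16 are bought.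
Abbreviations: TBSO = tert-butyldimethylsilyloxy, TESO = triethylsilyloxy, Bn = benzyl.

Step 1
Reactants: 1 4,4-dimethoxycyclohexa-2,5-dien-1-one; 2 (E)-3-(TBSO)prop-1-enylboronic acid pinacol ester
Product: 3 (5R)-5-[(1E)-3-(TBSO)prop-1-en-1-yl]-4,4-dimethoxycyclohex-2-en-1-one
Conditions: Rh(acac)(C2H4)2 (3 mol %), (R)-BINAP (3.3 mol %), KOH (0.5 equiv), dioxane/H2O 10:1, 60 °C; 1 in 1.5-fold excess
Reagents that add atoms: none
Why: Hayashi–Miyaura rhodium-catalysed asymmetric 1,4-addition desymmetrises the prochiral dienone, the (R)-BINAP alkenylrhodium species adding to the enantiotopic face opposite to that taken by the (S)-ligand with 2-cyclohexenone, which sets C5 as R.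

Step 2
Reactants: 3 (5R)-5-[(1E)-3-(TBSO)prop-1-en-1-yl]-4,4-dimethoxycyclohex-2-en-1-one
Product: 5 (5S,6S)-5-[(1E)-3-(TBSO)prop-1-en-1-yl]-4,4-dimethoxy-6-methylcyclohex-2-en-1-one, via lithium dienolate 4 (not isolated)
Conditions: LiN(i-Pr)2 (LDA, 1.1 equiv), THF, −78 °C; then MeI, −78 → −20 °C
Reagents that add atoms: iodomethane, CI
Why: Kinetic α′-deprotonation of the enone (the only enolisable site, the γ-carbon being the ketal) followed by enolate C-methylation, the methyl entering trans to the C5 chain at a centre that is re-enolised in step 3.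

Step 3
Reactants: 5 (5S,6S)-5-[(1E)-3-(TBSO)prop-1-en-1-yl]-4,4-dimethoxy-6-methylcyclohex-2-en-1-one
Product: 7 methyl 2-{(1S,6S)-6-[(1E)-3-(TBSO)prop-1-en-1-yl]-5,5-dimethoxy-1-methyl-2-oxocyclohex-3-en-1-yl}acetate, via lithium dienolate 6 (not isolated)
Conditions: LDA (1.2 equiv), THF/DMPU, −78 °C; then BrCH2CO2Me, −78 → −30 °C
Reagents that add atoms: methyl bromoacetate, COC(=O)CBr
Why: Enolate C-alkylation of the tetrasubstituted dienolate builds the quaternary carbon, the electrophile approaching anti to the vicinal alkenyl group so that the acetate arm ends trans and the methyl cis to it (1S).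

Step 4
Reactants: 7 methyl 2-{(1S,6S)-6-[(1E)-3-(TBSO)prop-1-en-1-yl]-5,5-dimethoxy-1-methyl-2-oxocyclohex-3-en-1-yl}acetate
Product: 8 methyl 2-{(1S,6S)-6-[3-(TBSO)propyl]-5,5-dimethoxy-1-methyl-2-oxocyclohexyl}acetate
Conditions: H2 (1 atm), 10 % Pd/C, EtOAc, rt
Reagents that add atoms: none
Why: Heterogeneous catalytic hydrogenation saturates the enone C=C and the side-chain alkene while ketone, ketal, ester and silyl ether survive, and no stereocentre is formed.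

Step 5
Reactants: 8 methyl 2-{(1S,6S)-6-[3-(TBSO)propyl]-5,5-dimethoxy-1-methyl-2-oxocyclohexyl}acetate
Product: 9 methyl 2-{(1S,2S,6S)-6-[3-(TBSO)propyl]-2-hydroxy-5,5-dimethoxy-1,2-dimethylcyclohexyl}acetate
Conditions: CeCl3 (anhydrous), MeLi, THF, −78 °C
Reagents that add atoms: methyllithium, [Li]C
Why: Organocerium 1,2-addition (non-basic, ketone-selective over the ester) occurs axially in the chair that has the C6 chain equatorial and the C1 methyl axial, anti to that methyl, because the other chair places the C6 chain syn-axial to the incoming reagent, so the new hydroxyl ends cis to the C1 methyl (2S).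

Step 6
Reactants: 9 methyl 2-{(1S,2S,6S)-6-[3-(TBSO)propyl]-2-hydroxy-5,5-dimethoxy-1,2-dimethylcyclohexyl}acetate
Product: 10 methyl 2-{(1S,2S,6S)-6-[3-(TBSO)propyl]-5,5-dimethoxy-1,2-dimethyl-2-(TESO)cyclohexyl}acetate
Conditions: Et3SiOTf, 2,6-lutidine, CH2Cl2, −78 → 0 °C
Reagents that add atoms: triethylsilyl trifluoromethanesulfonate, CC[Si](CC)(CC)OS(=O)(=O)C(F)(F)F
Why: Silyl triflate O-silylation caps the hindered tertiary alcohol, which would otherwise cyclise onto the later iodide and quench the alkyllithium, and no stereocentre is touched.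

Step 7
Reactants: 10 methyl 2-{(1S,2S,6S)-6-[3-(TBSO)propyl]-5,5-dimethoxy-1,2-dimethyl-2-(TESO)cyclohexyl}acetate
Product: 11 2-{(1S,2S,6S)-6-[3-(TBSO)propyl]-5,5-dimethoxy-1,2-dimethyl-2-(TESO)cyclohexyl}ethan-1-ol
Conditions: LiAlH4, THF, 0 °C
Reagents that add atoms: none
Why: Hydride reduction of the ester to the primary alcohol leaves ketal and silyl ethers intact and creates no stereocentre.

Step 8
Reactants: 11 2-{(1S,2S,6S)-6-[3-(TBSO)propyl]-5,5-dimethoxy-1,2-dimethyl-2-(TESO)cyclohexyl}ethan-1-ol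
Product: 12 tert-butyl(3-{(1S,2S,3S)-2-(2-iodoethyl)-6,6-dimethoxy-2,3-dimethyl-3-(TESO)cyclohexyl}propoxy)dimethylsilane
Conditions: I2, PPh3, imidazole, CH2Cl2, 0 °C → rt
Reagents that add atoms: iodine, II
Why: Appel-type (Garegg–Samuelsson) iodination converts the unhindered primary alcohol into the iodide by SN2 displacement of the alkoxyphosphonium, with no stereocentre involved.

Step 9
Reactants: 13 5-bromo-2-methylpent-2-ene; 14 lithium acetylide–ethylenediamine complex (LiC≡CH·H2NCH2CH2NH2)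
Product: 15 6-methylhept-5-en-1-yne
Conditions: DMSO, 10 °C → rt
Reagents that add atoms: none
Why: SN2 alkylation of the acetylide by the primary homoallylic bromide gives the terminal enyne, with no stereocentre formed.

Step 10
Reactants: 15 6-methylhept-5-en-1-yne; 16 (2S)-2-[(benzyloxy)methyl]oxirane
Product: 19 (2S,4E)-1-(benzyloxy)-5,9-dimethyldeca-4,8-dien-2-ol, via vinylalane 17 (not isolated), via lithium alanate 18 (not isolated)
Conditions: AlMe3 (2 equiv), Cp2ZrCl2 (0.25 equiv), CH2Cl2, 0 °C → rt; then n-BuLi, hexane, −78 → 0 °C; then 16, THF, −30 °C → rt; aq. Rochelle salt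
Reagents that add atoms: trimethylaluminium, C[Al](C)C
Why: Negishi zirconium-catalysed syn-methylalumination fixes the E trisubstituted alkene, and the derived alanate opens the epoxide at its terminal carbon with retention of alkene geometry, the carbinol stereocentre coming unchanged from 16.

Step 11
Reactants: 19 (2S,4E)-1-(benzyloxy)-5,9-dimethyldeca-4,8-dien-2-ol
Product: 20 (2S)-1-(benzyloxy)-3-[(2R,3R)-3-methyl-3-(4-methylpent-3-en-1-yl)oxiran-2-yl]propan-2-ol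
Conditions: VO(acac)2 (5 mol %), t-BuOOH (1.5 equiv, in decane), CH2Cl2, 0 °C → rt; aq. Na2S2O3/NaHCO3
Reagents that add atoms: tert-butyl hydroperoxide, CC(C)(C)OO
Why: Hydroxyl-directed vanadium-catalysed epoxidation touches only the homoallylic alkene, and the chair-like vanadate transition state (CH2OBn equatorial, alkene turned away by A(1,3) strain from the cis methyl) delivers oxygen to give the 1,3-syn epoxy alcohol, that is the (2R,3R)-oxirane.

Step 12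
Reactants: 20 (2S)-1-(benzyloxy)-3-[(2R,3R)-3-methyl-3-(4-methylpent-3-en-1-yl)oxiran-2-yl]propan-2-ol
Product: 21 (2R)-1-(benzyloxy)-3-[(2R,3R)-3-methyl-3-(4-methylpent-3-en-1-yl)oxiran-2-yl]propan-2-yl 4-nitrobenzoate
Conditions: 4-O2NC6H4CO2H, PPh3, DIAD, THF, 0 °C → rt
Reagents that add atoms: 4-nitrobenzoic acid, OC(=O)c1ccc(cc1)[N+](=O)[O-]
Why: Mitsunobu esterification inverts the carbinol by SN2 displacement of the alkoxyphosphonium (S to R), turning the 1,3-syn into the required 1,3-anti relationship.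

Step 13
Reactants: 21 (2R)-1-(benzyloxy)-3-[(2R,3R)-3-methyl-3-(4-methylpent-3-en-1-yl)oxiran-2-yl]propan-2-yl 4-nitrobenzoate
Product: 23 (2S,3R,5R)-5-[(benzyloxy)methyl]-2-methyl-2-(4-methylpent-3-en-1-yl)oxolan-3-ol, via anti-epoxy alcohol 22 (not isolated)
Conditions: K2CO3, MeOH, 0 °C; work-up; then CSA (10 mol %), CH2Cl2, 0 °C
Reagents that add atoms: none
Why: Transesterification frees the alcohol, and acid-catalysed 5-endo epoxide opening at the tertiary carbon proceeds with inversion there (C2 becomes S) and retention at C3 and C5, closing the oxolane with hydroxyl, methyl and CH2OBn all cis.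

Step 14
Reactants: 23 (2S,3R,5R)-5-[(benzyloxy)methyl]-2-methyl-2-(4-methylpent-3-en-1-yl)oxolan-3-ol
Product: 24 (2S,3R,5R)-5-[(benzyloxy)methyl]-3-(TBSO)-2-methyl-2-(4-methylpent-3-en-1-yl)oxolane
Conditions: t-BuMe2SiOTf, 2,6-lutidine, CH2Cl2, −78 °C
Reagents that add atoms: tert-butyldimethylsilyl trifluoromethanesulfonate, CC(C)(C)[Si](C)(C)OS(=O)(=O)C(F)(F)F
Why: Silyl triflate O-silylation protects the hindered secondary alcohol against the later oxidations, with no change at any stereocentre.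

Step 15
Reactants: 24 (2S,3R,5R)-5-[(benzyloxy)methyl]-3-(TBSO)-2-methyl-2-(4-methylpent-3-en-1-yl)oxolane
Product: 25 [(2R,4R,5S)-4-(TBSO)-5-methyl-5-(4-methylpent-3-en-1-yl)oxolan-2-yl]methanol
Conditions: lithium 4,4′-di-tert-butylbiphenylide (LiC20H26, LiDBB), THF, −78 °C
Reagents that add atoms: none
Why: Single-electron-transfer reductive debenzylation cleaves the benzyl ether without touching the isolated trisubstituted alkene or the silyl ether.

Step 16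
Reactants: 25 [(2R,4R,5S)-4-(TBSO)-5-methyl-5-(4-methylpent-3-en-1-yl)oxolan-2-yl]methanol
Product: 26 (2R,4R,5S)-4-(TBSO)-5-methyl-5-(4-methylpent-3-en-1-yl)oxolane-2-carbaldehyde
Conditions: Dess–Martin periodinane, NaHCO3, CH2Cl2, rt
Reagents that add atoms: none
Why: Dess–Martin oxidation gives the α-alkoxy aldehyde under neutral buffered conditions that do not epimerise C2.

Step 17
Reactants: 26 (2R,4R,5S)-4-(TBSO)-5-methyl-5-(4-methylpent-3-en-1-yl)oxolane-2-carbaldehyde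
Product: 27 (2S,3R,5R)-3-(TBSO)-5-ethynyl-2-methyl-2-(4-methylpent-3-en-1-yl)oxolane
Conditions: MeC(O)C(N2)P(O)(OMe)2, K2CO3, MeOH, 0 °C → rt
Reagents that add atoms: dimethyl (1-diazo-2-oxopropyl)phosphonate, COP(=O)(OC)C(=[N+]=[N-])C(C)=O
Why: Ohira–Bestmann (Seyferth–Gilbert) homologation converts the aldehyde into the terminal alkyne under mild carbonate conditions that leave the α-alkoxy stereocentre intact.

Step 18
Reactants: 27 (2S,3R,5R)-3-(TBSO)-5-ethynyl-2-methyl-2-(4-methylpent-3-en-1-yl)oxolane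
Product: 29 (2S,3R,5R)-3-(TBSO)-5-[(1E)-1-iodoprop-1-en-2-yl]-2-methyl-2-(4-methylpent-3-en-1-yl)oxolane, via vinylalane 28 (not isolated)
Conditions: AlMe3 (3 equiv), Cp2ZrCl2 (0.5 equiv), H2O (1 equiv), CH2Cl2, −20 °C → rt; then I2, THF, −30 °C
Reagents that add atoms: trimethylaluminium, C[Al](C)C; iodine, II
Why: Negishi syn-carboalumination of the terminal alkyne followed by iodinolysis with retention gives the E vinyl iodide as a single regio- and stereoisomer.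

Step 19
Reactants: 12 tert-butyl(3-{(1S,2S,3S)-2-(2-iodoethyl)-6,6-dimethoxy-2,3-dimethyl-3-(TESO)cyclohexyl}propoxy)dimethylsilane; 29 (2S,3R,5R)-3-(TBSO)-5-[(1E)-1-iodoprop-1-en-2-yl]-2-methyl-2-(4-methylpent-3-en-1-yl)oxolane
Product: 32 (2S,3R,5R)-3-(TBSO)-5-[(2E)-5-{(1S,2S,6S)-6-[3-(TBSO)propyl]-5,5-dimethoxy-1,2-dimethyl-2-(TESO)cyclohexyl}pent-2-en-2-yl]-2-methyl-2-(4-methylpent-3-en-1-yl)oxolane, via alkyllithium 30 (not isolated), via lithium borinate 31 (not isolated)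
Conditions: 12, t-BuLi (2.1 equiv), B-methoxy-9-BBN, Et2O/THF, −78 °C → rt; then 29, Pd(dppf)Cl2 (5 mol %), AsPh3, Cs2CO3, DMF/H2O, rt
Reagents that add atoms: none
Why: B-alkyl Suzuki–Miyaura coupling, in which iodine–lithium exchange and boron trapping give an alkyl-9-BBN ate complex that transmetalates to the vinylpalladium from 29, joins the fragments with retention of the E geometry and no new stereocentre.

Step 20
Reactants: 32 (2S,3R,5R)-3-(TBSO)-5-[(2E)-5-{(1S,2S,6S)-6-[3-(TBSO)propyl]-5,5-dimethoxy-1,2-dimethyl-2-(TESO)cyclohexyl}pent-2-en-2-yl]-2-methyl-2-(4-methylpent-3-en-1-yl)oxolane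
Product: 33 (2S,3S,4S)-2-[3-(TBSO)propyl]-3,4-dimethyl-3-{(3E)-4-[(2R,4R,5S)-4-(TBSO)-5-methyl-5-(4-methylpent-3-en-1-yl)oxolan-2-yl]pent-3-en-1-yl}-4-(TESO)cyclohexan-1-one
Conditions: PPTS (cat.), acetone/H2O 10:1, rt
Reagents that add atoms: water, O
Why: Mild acid-catalysed ketal hydrolysis unmasks the ring ketone under conditions too weak to cleave the silyl ethers or epimerise the α-carbon.

Step 21
Reactants: 33 (2S,3S,4S)-2-[3-(TBSO)propyl]-3,4-dimethyl-3-{(3E)-4-[(2R,4R,5S)-4-(TBSO)-5-methyl-5-(4-methylpent-3-en-1-yl)oxolan-2-yl]pent-3-en-1-yl}-4-(TESO)cyclohexan-1-one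
Product: 34 (1R,2S,3S,4S)-2-[3-(TBSO)propyl]-3,4-dimethyl-3-{(3E)-4-[(2R,4R,5S)-4-(TBSO)-5-methyl-5-(4-methylpent-3-en-1-yl)oxolan-2-yl]pent-3-en-1-yl}-1-(prop-1-en-2-yl)-4-(TESO)cyclohexan-1-ol (major C1 epimer; both epimers are carried on)
Conditions: CH2=C(CH3)MgBr, CeCl3, THF, −78 → 0 °C
Reagents that add atoms: isopropenylmagnesium bromide, CC(=C)[Mg]Br
Why: Organocerium 1,2-addition to the hindered enolisable ketone gives the tertiary allylic alcohol without enolisation, the new carbinol centre (attack anti to the neighbouring chain expected) being erased in step 22.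

Step 22
Reactants: 34 (1R,2S,3S,4S)-2-[3-(TBSO)propyl]-3,4-dimethyl-3-{(3E)-4-[(2R,4R,5S)-4-(TBSO)-5-methyl-5-(4-methylpent-3-en-1-yl)oxolan-2-yl]pent-3-en-1-yl}-1-(prop-1-en-2-yl)-4-(TESO)cyclohexan-1-ol
Product: 36 (2Z)-2-[(2R,3S,4S)-2-[3-(TBSO)propyl]-3,4-dimethyl-3-{(3E)-4-[(2R,4R,5S)-4-(TBSO)-5-methyl-5-(4-methylpent-3-en-1-yl)oxolan-2-yl]pent-3-en-1-yl}-4-(TESO)cyclohexylidene]propanal, via allylic chlorochromate 35 (not isolated)
Conditions: pyridinium chlorochromate [C5H5NH][CrO3Cl] (3 equiv), NaOAc, 4 Å MS, CH2Cl2, rt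
Reagents that add atoms: none
Why: Babler–Dauben oxidative transposition ([3,3] shift of the tertiary chromate ester, then oxidation of the primary ester) gives the tetrasubstituted enal, and the chair transition state puts the less substituted ring CH2 next to the vinyl methyl to minimise A(1,2)/A(1,3) strain, so the aldehyde ends cis to the chain-bearing ring carbon (2Z).

Step 23
Reactants: 36 (2Z)-2-[(2R,3S,4S)-2-[3-(TBSO)propyl]-3,4-dimethyl-3-{(3E)-4-[(2R,4R,5S)-4-(TBSO)-5-methyl-5-(4-methylpent-3-en-1-yl)oxolan-2-yl]pent-3-en-1-yl}-4-(TESO)cyclohexylidene]propanal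
Product: 37 (2Z)-2-[(2R,3S,4S)-4-hydroxy-2-(3-hydroxypropyl)-3-{(3E)-4-[(2R,4R,5S)-4-hydroxy-5-methyl-5-(4-methylpent-3-en-1-yl)oxolan-2-yl]pent-3-en-1-yl}-3,4-dimethylcyclohexylidene]propanal (CNP0155390.1)
Conditions: HF·pyridine, pyridine, THF, 0 °C → rt
Reagents that add atoms: none
Why: Buffered fluoride desilylation removes the two TBS ethers and the TES ether under non-basic conditions that avoid γ-deprotonation of the enal, leaving all stereocentres and both alkene geometries as set.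

**Compound list**
1 | 4,4-dimethoxycyclohexa-2,5-dien-1-one | COC1(OC)C=CC(=O)C=C1 | starting material
2 | tert-butyldimethyl{[(2E)-3-(4,4,5,5-tetramethyl-1,3,2-dioxaborolan-2-yl)prop-2-en-1-yl]oxy}silane | CC(C)(C)[Si](C)(C)OC/C=C/B1OC(C)(C)C(C)(C)O1 | starting material
3 | (5R)-5-[(1E)-3-(TBSO)prop-1-en-1-yl]-4,4-dimethoxycyclohex-2-en-1-one | O=C1C[C@H](/C=C/CO[Si](C)(C)C(C)(C)C)C(OC)(OC)C=C1 | intermediate
4 | lithium dienolate of 3 (O–C1=C6, 5S) | [Li+].[O-]C1=C[C@H](/C=C/CO[Si](C)(C)C(C)(C)C)C(OC)(OC)C=C1 | intermediate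
5 | (5S,6S)-5-[(1E)-3-(TBSO)prop-1-en-1-yl]-4,4-dimethoxy-6-methylcyclohex-2-en-1-one | C[C@H]1[C@H](/C=C/CO[Si](C)(C)C(C)(C)C)C(OC)(OC)C=CC1=O | intermediate
6 | lithium dienolate of 5 (O–C1=C6 bearing the methyl, 5S) | [Li+].[O-]C1=C(C)[C@H](/C=C/CO[Si](C)(C)C(C)(C)C)C(OC)(OC)C=C1 | intermediate
7 | methyl 2-{(1S,6S)-6-[(1E)-3-(TBSO)prop-1-en-1-yl]-5,5-dimethoxy-1-methyl-2-oxocyclohex-3-en-1-yl}acetate | COC(=O)C[C@@]1(C)[C@H](/C=C/CO[Si](C)(C)C(C)(C)C)C(OC)(OC)C=CC1=O | intermediate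
8 | methyl 2-{(1S,6S)-6-[3-(TBSO)propyl]-5,5-dimethoxy-1-methyl-2-oxocyclohexyl}acetate | COC(=O)C[C@@]1(C)[C@H](CCCO[Si](C)(C)C(C)(C)C)C(OC)(OC)CCC1=O | intermediate
9 | methyl 2-{(1S,2S,6S)-6-[3-(TBSO)propyl]-2-hydroxy-5,5-dimethoxy-1,2-dimethylcyclohexyl}acetate | COC(=O)C[C@@]1(C)[C@H](CCCO[Si](C)(C)C(C)(C)C)C(OC)(OC)CC[C@]1(C)O | intermediate
10 | methyl 2-{(1S,2S,6S)-6-[3-(TBSO)propyl]-5,5-dimethoxy-1,2-dimethyl-2-(TESO)cyclohexyl}acetate | COC(=O)C[C@@]1(C)[C@H](CCCO[Si](C)(C)C(C)(C)C)C(OC)(OC)CC[C@]1(C)O[Si](CC)(CC)CC | intermediate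
11 | 2-{(1S,2S,6S)-6-[3-(TBSO)propyl]-5,5-dimethoxy-1,2-dimethyl-2-(TESO)cyclohexyl}ethan-1-ol | OCC[C@@]1(C)[C@H](CCCO[Si](C)(C)C(C)(C)C)C(OC)(OC)CC[C@]1(C)O[Si](CC)(CC)CC | intermediate
12 | tert-butyl(3-{(1S,2S,3S)-2-(2-iodoethyl)-6,6-dimethoxy-2,3-dimethyl-3-(TESO)cyclohexyl}propoxy)dimethylsilane | ICC[C@@]1(C)[C@H](CCCO[Si](C)(C)C(C)(C)C)C(OC)(OC)CC[C@]1(C)O[Si](CC)(CC)CC | intermediate
13 | 5-bromo-2-methylpent-2-ene | CC(C)=CCCBr | starting material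
14 | lithium acetylide–ethylenediamine complex | [Li+].[C-]#C.NCCN | starting material
15 | 6-methylhept-5-en-1-yne | CC(C)=CCCC#C | intermediate
16 | (2S)-2-[(benzyloxy)methyl]oxirane | C1O[C@@H]1COCc2ccccc2 | starting material
17 | dimethyl[(1E)-2,6-dimethylhepta-1,5-dien-1-yl]alane | C[Al](C)/C=C(\C)CCC=C(C)C | intermediate
18 | lithium butyl(dimethyl)[(1E)-2,6-dimethylhepta-1,5-dien-1-yl]aluminate | [Li+].CCCC[Al-](C)(C)/C=C(\C)CCC=C(C)C | intermediate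
19 | (2S,4E)-1-(benzyloxy)-5,9-dimethyldeca-4,8-dien-2-ol | CC(C)=CCC/C(C)=C/C[C@H](O)COCc1ccccc1 | intermediate
20 | (2S)-1-(benzyloxy)-3-[(2R,3R)-3-methyl-3-(4-methylpent-3-en-1-yl)oxiran-2-yl]propan-2-ol | CC(C)=CCC[C@@]1(C)O[C@@H]1C[C@H](O)COCc1ccccc1 | intermediate
21 | (2R)-1-(benzyloxy)-3-[(2R,3R)-3-methyl-3-(4-methylpent-3-en-1-yl)oxiran-2-yl]propan-2-yl 4-nitrobenzoate | CC(C)=CCC[C@@]1(C)O[C@@H]1C[C@@H](OC(=O)c1ccc(cc1)[N+](=O)[O-])COCc1ccccc1 | intermediate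
22 | (2R)-1-(benzyloxy)-3-[(2R,3R)-3-methyl-3-(4-methylpent-3-en-1-yl)oxiran-2-yl]propan-2-ol | CC(C)=CCC[C@@]1(C)O[C@@H]1C[C@@H](O)COCc1ccccc1 | intermediate
23 | (2S,3R,5R)-5-[(benzyloxy)methyl]-2-methyl-2-(4-methylpent-3-en-1-yl)oxolan-3-ol | CC(C)=CCC[C@]1(C)O[C@@H](COCc2ccccc2)C[C@H]1O | intermediate
24 | (2S,3R,5R)-5-[(benzyloxy)methyl]-3-(TBSO)-2-methyl-2-(4-methylpent-3-en-1-yl)oxolane | CC(C)=CCC[C@]1(C)O[C@@H](COCc2ccccc2)C[C@H]1O[Si](C)(C)C(C)(C)C | intermediate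
25 | [(2R,4R,5S)-4-(TBSO)-5-methyl-5-(4-methylpent-3-en-1-yl)oxolan-2-yl]methanol | CC(C)=CCC[C@]1(C)O[C@@H](CO)C[C@H]1O[Si](C)(C)C(C)(C)C | intermediate
26 | (2R,4R,5S)-4-(TBSO)-5-methyl-5-(4-methylpent-3-en-1-yl)oxolane-2-carbaldehyde | CC(C)=CCC[C@]1(C)O[C@@H](C=O)C[C@H]1O[Si](C)(C)C(C)(C)C | intermediate
27 | (2S,3R,5R)-3-(TBSO)-5-ethynyl-2-methyl-2-(4-methylpent-3-en-1-yl)oxolane | CC(C)=CCC[C@]1(C)O[C@@H](C#C)C[C@H]1O[Si](C)(C)C(C)(C)C | intermediate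
28 | dimethyl{(1E)-2-[(2R,4R,5S)-4-(TBSO)-5-methyl-5-(4-methylpent-3-en-1-yl)oxolan-2-yl]prop-1-en-1-yl}alane | CC(C)=CCC[C@]1(C)O[C@@H](/C(C)=C/[Al](C)C)C[C@H]1O[Si](C)(C)C(C)(C)C | intermediate
29 | (2S,3R,5R)-3-(TBSO)-5-[(1E)-1-iodoprop-1-en-2-yl]-2-methyl-2-(4-methylpent-3-en-1-yl)oxolane | CC(C)=CCC[C@]1(C)O[C@@H](/C(C)=C/I)C[C@H]1O[Si](C)(C)C(C)(C)C | intermediate
30 | {2-[(1S,2S,6S)-6-[3-(TBSO)propyl]-5,5-dimethoxy-1,2-dimethyl-2-(TESO)cyclohexyl]ethyl}lithium | [Li]CC[C@@]1(C)[C@H](CCCO[Si](C)(C)C(C)(C)C)C(OC)(OC)CC[C@]1(C)O[Si](CC)(CC)CC | intermediate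
31 | lithium 9-{2-[(1S,2S,6S)-6-[3-(TBSO)propyl]-5,5-dimethoxy-1,2-dimethyl-2-(TESO)cyclohexyl]ethyl}-9-methoxy-9-boranuidabicyclo[3.3.1]nonane | [Li+].CO[B-]1(CC[C@@]2(C)[C@H](CCCO[Si](C)(C)C(C)(C)C)C(OC)(OC)CC[C@]2(C)O[Si](CC)(CC)CC)C2CCCC1CCC2 | intermediate
32 | (2S,3R,5R)-3-(TBSO)-5-[(2E)-5-{(1S,2S,6S)-6-[3-(TBSO)propyl]-5,5-dimethoxy-1,2-dimethyl-2-(TESO)cyclohexyl}pent-2-en-2-yl]-2-methyl-2-(4-methylpent-3-en-1-yl)oxolane | CC(C)=CCC[C@]1(C)O[C@@H](/C(C)=C/CC[C@@]2(C)[C@H](CCCO[Si](C)(C)C(C)(C)C)C(OC)(OC)CC[C@]2(C)O[Si](CC)(CC)CC)C[C@H]1O[Si](C)(C)C(C)(C)C | intermediate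
33 | (2S,3S,4S)-2-[3-(TBSO)propyl]-3,4-dimethyl-3-{(3E)-4-[(2R,4R,5S)-4-(TBSO)-5-methyl-5-(4-methylpent-3-en-1-yl)oxolan-2-yl]pent-3-en-1-yl}-4-(TESO)cyclohexan-1-one | CC(C)=CCC[C@]1(C)O[C@@H](/C(C)=C/CC[C@@]2(C)[C@H](CCCO[Si](C)(C)C(C)(C)C)C(=O)CC[C@]2(C)O[Si](CC)(CC)CC)C[C@H]1O[Si](C)(C)C(C)(C)C | intermediate
34 | (1R,2S,3S,4S)-2-[3-(TBSO)propyl]-3,4-dimethyl-3-{(3E)-4-[(2R,4R,5S)-4-(TBSO)-5-methyl-5-(4-methylpent-3-en-1-yl)oxolan-2-yl]pent-3-en-1-yl}-1-(prop-1-en-2-yl)-4-(TESO)cyclohexan-1-ol (major C1 epimer) | CC(C)=CCC[C@]1(C)O[C@@H](/C(C)=C/CC[C@@]2(C)[C@H](CCCO[Si](C)(C)C(C)(C)C)[C@@](O)(C(C)=C)CC[C@]2(C)O[Si](CC)(CC)CC)C[C@H]1O[Si](C)(C)C(C)(C)C | intermediate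
35 | (2Z)-2-[(2R,3S,4S)-cyclohexylidene as in 36]propyl chlorochromate (CH2O–CrO2Cl in place of CHO) | CC(C)=CCC[C@]1(C)O[C@@H](/C(C)=C/CC[C@@]2(C)[C@H](CCCO[Si](C)(C)C(C)(C)C)/C(=C(/C)CO[Cr](=O)(=O)Cl)CC[C@]2(C)O[Si](CC)(CC)CC)C[C@H]1O[Si](C)(C)C(C)(C)C | intermediate
36 | (2Z)-2-[(2R,3S,4S)-2-[3-(TBSO)propyl]-3,4-dimethyl-3-{(3E)-4-[(2R,4R,5S)-4-(TBSO)-5-methyl-5-(4-methylpent-3-en-1-yl)oxolan-2-yl]pent-3-en-1-yl}-4-(TESO)cyclohexylidene]propanal | CC(C)=CCC[C@]1(C)O[C@@H](/C(C)=C/CC[C@@]2(C)[C@H](CCCO[Si](C)(C)C(C)(C)C)/C(=C(/C)C=O)CC[C@]2(C)O[Si](CC)(CC)CC)C[C@H]1O[Si](C)(C)C(C)(C)C | intermediate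
37 | (2Z)-2-[(2R,3S,4S)-4-hydroxy-2-(3-hydroxypropyl)-3-{(3E)-4-[(2R,4R,5S)-4-hydroxy-5-methyl-5-(4-methylpent-3-en-1-yl)oxolan-2-yl]pent-3-en-1-yl}-3,4-dimethylcyclohexylidene]propanal | CC(C)=CCC[C@]1(C)O[C@@H](/C(C)=C/CC[C@@]2(C)[C@H](CCCO)/C(=C(/C)C=O)CC[C@]2(C)O)C[C@H]1O | target

**Totals**
Total step count: 23.
Longest linear sequence: 15 steps (steps 9–23, from 13). The fragment A branch is 13 steps (steps 1–8, then 19–23).

**Three steps most likely to fail**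

Step 22 (oxidative transposition to the tetrasubstituted Z-enal). The hindered tertiary chromate may rearrange slowly, dehydrate, or give E/Z mixtures. The fallback sets out from ketone 33 and comes back at enal 36. Peterson olefination of 33 with lithiated 2-(trimethylsilyl)propanenitrile (LiN(i-Pr)2, THF, −78 °C → rt) gives the tetrasubstituted unsaturated nitrile, (2Z)-2-[cyclohexylidene as in 36]propanenitrile F8; the slim nitrile should prefer the side of the more substituted ring carbon. (i-Bu)2AlH (toluene, −78 °C), then mild aqueous acid, converts the nitrile into the aldehyde with the double-bond geometry kept, giving 36.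

Step 5 (facial selectivity of methyl addition next to the quaternary carbon). If the reagent takes the other face, the fallback sets out from ketone 8 and comes back at iodide 12.
- Wittig methylenation (Ph3PCH3Br, KOt-Bu, toluene, 80 °C) gives methyl 2-{(1S,6S)-6-[3-(TBSO)propyl]-5,5-dimethoxy-1-methyl-2-methylidenecyclohexyl}acetate F4.
- Dimethyldioxirane (acetone, 0 °C) epoxidises the face a nucleophile would take, so oxygen ends where the methyl would have gone, giving methyl 2-{(3S,4S,5S)-5-[3-(TBSO)propyl]-6,6-dimethoxy-4-methyl-1-oxaspiro[2.5]octan-4-yl}acetate F5.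
- LiAlH4 (THF, 0 °C → rt) opens the epoxide at CH2 and reduces the ester, giving 2-{(1S,2S,6S)-6-[3-(TBSO)propyl]-2-hydroxy-5,5-dimethoxy-1,2-dimethylcyclohexyl}ethan-1-ol F6.
- I2/PPh3/imidazole (0 °C) gives (1S,2S,3S)-3-[3-(TBSO)propyl]-2-(2-iodoethyl)-4,4-dimethoxy-1,2-dimethylcyclohexan-1-ol F7.
- Et3SiOTf/2,6-lutidine then gives 12.

Step 1 (rhodium alkenyl addition next to the ketal carbon; risk of low conversion, double addition or modest enantioselectivity). The fallback sets out from dienone 1 and comes back at keto ester 8.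
- Copper-catalysed asymmetric conjugate addition of bis[3-(TBSO)propyl]zinc (Cu(OTf)2 2 mol %, (R)-binaphthyl N,N-bis[(S)-1-phenylethyl]phosphoramidite 4 mol %, toluene, −25 °C) installs the saturated chain directly, giving (5S)-5-[3-(TBSO)propyl]-4,4-dimethoxycyclohex-2-en-1-one F1.
- LDA/MeI gives (5S,6S)-5-[3-(TBSO)propyl]-4,4-dimethoxy-6-methylcyclohex-2-en-1-one F2.
- LDA/BrCH2CO2Me gives methyl 2-{(1S,6S)-6-[3-(TBSO)propyl]-5,5-dimethoxy-1-methyl-2-oxocyclohex-3-en-1-yl}acetate F3.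
- H2, Pd/C gives 8.

**Further compounds**
F1 | step 1 | (5S)-5-[3-(TBSO)propyl]-4,4-dimethoxycyclohex-2-en-1-one | O=C1C[C@H](CCCO[Si](C)(C)C(C)(C)C)C(OC)(OC)C=C1
F2 | step 1 | (5S,6S)-5-[3-(TBSO)propyl]-4,4-dimethoxy-6-methylcyclohex-2-en-1-one | C[C@H]1[C@H](CCCO[Si](C)(C)C(C)(C)C)C(OC)(OC)C=CC1=O
F3 | step 1 | methyl 2-{(1S,6S)-6-[3-(TBSO)propyl]-5,5-dimethoxy-1-methyl-2-oxocyclohex-3-en-1-yl}acetate | COC(=O)C[C@@]1(C)[C@H](CCCO[Si](C)(C)C(C)(C)C)C(OC)(OC)C=CC1=O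
F4 | step 5 | methyl 2-{(1S,6S)-6-[3-(TBSO)propyl]-5,5-dimethoxy-1-methyl-2-methylidenecyclohexyl}acetate | COC(=O)C[C@@]1(C)[C@H](CCCO[Si](C)(C)C(C)(C)C)C(OC)(OC)CCC1=C
F5 | step 5 | methyl 2-{(3S,4S,5S)-5-[3-(TBSO)propyl]-6,6-dimethoxy-4-methyl-1-oxaspiro[2.5]octan-4-yl}acetate | COC(=O)C[C@@]1(C)[C@H](CCCO[Si](C)(C)C(C)(C)C)C(OC)(OC)CC[C@@]12CO2
F6 | step 5 | 2-{(1S,2S,6S)-6-[3-(TBSO)propyl]-2-hydroxy-5,5-dimethoxy-1,2-dimethylcyclohexyl}ethan-1-ol | OCC[C@@]1(C)[C@H](CCCO[Si](C)(C)C(C)(C)C)C(OC)(OC)CC[C@]1(C)O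
F7 | step 5 | (1S,2S,3S)-3-[3-(TBSO)propyl]-2-(2-iodoethyl)-4,4-dimethoxy-1,2-dimethylcyclohexan-1-ol | ICC[C@@]1(C)[C@H](CCCO[Si](C)(C)C(C)(C)C)C(OC)(OC)CC[C@]1(C)O
F8 | step 22 | (2Z)-2-[(2R,3S,4S)-2-[3-(TBSO)propyl]-3,4-dimethyl-3-{(3E)-4-[(2R,4R,5S)-4-(TBSO)-5-methyl-5-(4-methylpent-3-en-1-yl)oxolan-2-yl]pent-3-en-1-yl}-4-(TESO)cyclohexylidene]propanenitrile | CC(C)=CCC[C@]1(C)O[C@@H](/C(C)=C/CC[C@@]2(C)[C@H](CCCO[Si](C)(C)C(C)(C)C)/C(=C(/C)C#N)CC[C@]2(C)O[Si](CC)(CC)CC)C[C@H]1O[Si](C)(C)C(C)(C)C
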